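Ring A (C1–C4, C4a, C8a) is disconnected at C1–C8a. Decalin locants: C1 bears the propanoic acid chain, C2 the isopropylidene, C5 the arylmethyl group. C8a, the methyl-bearing fusion carbon shared with ring B, is a latent tertiary carbocation, and C1 is enolisable once C2 is a ketone. The key step, a Lewis-acid-promoted cationic cyclisation, lets the enol of a β-keto ester capture the C8a cation of a ring-B cyclohexene, closing ring A and setting the quaternary centre and trans ring fusion. The precursor is a monocyclic cyclohexene β-keto ester whose C4a, C5 and C6 stereocentres come from one catalytic enantioselective Diels–Alder reaction.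

Key step: step 10

Remark on conventions: monocyclic intermediates 13–18 are described with their future decalin locants (ring B = C4a, C5, C6, C7, C8, C8a). β is the face of the C8a methyl group; in the target 5-CH3 and the C1 chain are β, and H-4a, 5-CH2Ar and 6-CH3 are α.

Remark on the chemistry (assumption): the (R)-oxazaborolidine in step 7 is assumed to give the enantiomer drawn; if the sense of induction is opposite, the (S)-catalyst is used.

Step 1
Reactants: 1 2,6-dimethylbenzene-1,4-diol
Product: 2 2,5-dimethoxy-1,3-dimethylbenzene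
Conditions: MeI, K2CO3, acetone, reflux
Reagents that add atoms: iodomethane, CI
Why: Williamson O-methylation of both phenols protects the hydroquinone as its dimethyl ether for the organometallic and Lewis-acid steps that follow.

Step 2
Reactants: 2 2,5-dimethoxy-1,3-dimethylbenzene
Product: 3 1-(bromomethyl)-2,5-dimethoxy-3-methylbenzene
Conditions: N-bromosuccinimide (1.0 equiv), azobis(isobutyronitrile) (cat.), PhCF3, 85 °C
Reagents that add atoms: N-bromosuccinimide, O=C1CCC(=O)N1Br
Why: Wohl–Ziegler radical bromination with one equivalent of reagent in a non-polar solvent should functionalise one of the two equivalent benzylic methyl groups rather than the ring.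

Step 3
Reactants: 4 (E)-but-2-enal
Product: 6 (Z)-2-bromobut-2-enal, via 2,3-dibromobutanal 5 (not isolated)
Conditions: Br2, CH2Cl2, 0 °C; then Et3N, 0 → 25 °C
Reagents that add atoms: bromine, BrBr
Why: Bromine addition followed by amine-mediated E1cB loss of HBr should give the thermodynamically preferred α-bromo enal in which formyl and methyl are trans.

Step 4
Reactants: 3 1-(bromomethyl)-2,5-dimethoxy-3-methylbenzene; 6 (Z)-2-bromobut-2-enal
Product: 8 (E)-2-[(2,5-dimethoxy-3-methylphenyl)methyl]but-2-enal, via benzylic zinc bromide 7 (not isolated)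
Conditions: Zn dust, LiCl, THF, 25 °C; then 6, Pd(OAc)2 (2 mol %), 2-dicyclohexylphosphino-2′,6′-dimethoxybiphenyl (4 mol %), THF, 0 → 25 °C
Reagents that add atoms: none
Why: Zinc insertion into the benzylic bromide and Negishi cross-coupling with the vinyl bromide, which retains the alkene geometry, should give the trisubstituted enal with formyl trans to the β-methyl group.

Step 5
Reactants: 9 methyl 4-oxobutanoate; 10 2-(triphenyl-λ5-phosphanylidene)propanal
Product: 11 methyl (E)-5-methyl-6-oxohex-4-enoate
Conditions: toluene, 80 °C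
Reagents that add atoms: none
Why: Wittig olefination of the aliphatic aldehyde with the stabilised α-branched ylide is (E)-selective and leaves the methyl ester untouched.

Step 6
Reactants: 11 methyl (E)-5-methyl-6-oxohex-4-enoate
Product: 12 methyl (E)-5-methylhepta-4,6-dienoate
Conditions: Ph3PCH3Br, KOtBu, THF, 0 °C; then 11, −78 → 0 °C
Reagents that add atoms: methyltriphenylphosphonium bromide, C[P+](c1ccccc1)(c1ccccc1)c1ccccc1.[Br-]
Why: Wittig methylenation of the enal at low temperature should convert the formyl group into the terminal vinyl group without touching the ester or the (E)-trisubstituted alkene.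

Step 7
Reactants: 12 methyl (E)-5-methylhepta-4,6-dienoate; 8 (E)-2-[(2,5-dimethoxy-3-methylphenyl)methyl]but-2-enal
Product: 13 methyl 3-[(1S,5S,6R)-6-[(2,5-dimethoxy-3-methylphenyl)methyl]-6-formyl-2,5-dimethylcyclohex-2-en-1-yl]propanoate
Conditions: (R)-3,3-diphenyl-1-(2-methylphenyl)tetrahydro-1H,3H-pyrrolo[1,2-c][1,3,2]oxazaborole (20 mol %), HN(SO2CF3)2 (20 mol %), CH2Cl2, −78 → −20 °C
Reagents that add atoms: none
Why: In this enantioselective Diels–Alder reaction under protonated-oxazaborolidine catalysis the 1-alkyl group of the diene directs the "ortho" regiochemistry (C4a–C5 bond), the endo formyl group ends up cis to the C4a side chain, the (E)-dienophile places the 6-methyl group trans to formyl and cis to the arylmethyl group, and the catalyst fixes the absolute configuration of all three centres.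

Step 8
Reactants: 13 methyl 3-[(1S,5S,6R)-6-[(2,5-dimethoxy-3-methylphenyl)methyl]-6-formyl-2,5-dimethylcyclohex-2-en-1-yl]propanoate
Product: 15 3-[(1S,5S,6S)-6-[(2,5-dimethoxy-3-methylphenyl)methyl]-2,5,6-trimethylcyclohex-2-en-1-yl]propanoic acid, via hydrazone acid 14 (not isolated)
Conditions: KOH, diethylene glycol, 110 °C; then N2H4·H2O, 130 → 200 °C; HCl work-up
Reagents that add atoms: potassium hydroxide, [K+].[OH-]
Why: One-pot saponification and Wolff–Kishner reduction (Huang-Minlon procedure) should turn the hindered formyl group into the C5 methyl group and deliver the free acid, while the isolated alkene and the three non-enolisable stereocentres are untouched.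

Step 9
Reactants: 15 3-[(1S,5S,6S)-6-[(2,5-dimethoxy-3-methylphenyl)methyl]-2,5,6-trimethylcyclohex-2-en-1-yl]propanoic acid; 16 potassium 3-methoxy-3-oxopropanoate
Product: 18 methyl 5-[(1S,5S,6S)-6-[(2,5-dimethoxy-3-methylphenyl)methyl]-2,5,6-trimethylcyclohex-2-en-1-yl]-3-oxopentanoate, via acyl imidazolide 17 (not isolated)
Conditions: 1,1′-carbonyldiimidazole, THF, 25 °C; then 16, MgCl2, Et3N, THF–MeCN, 25 → 45 °C; 1 M HCl work-up
Reagents that add atoms: none
Why: In this Masamune–Brooks homologation the acyl imidazolide acylates the magnesium enolate of the malonate half-ester, and decarboxylation gives the β-keto ester without any epimerisable intermediate.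

Step 10
Reactants: 18 methyl 5-[(1S,5S,6S)-6-[(2,5-dimethoxy-3-methylphenyl)methyl]-2,5,6-trimethylcyclohex-2-en-1-yl]-3-oxopentanoate
Product: 19 methyl (1S,4aR,5S,6S,8aR)-5-[(2,5-dimethoxy-3-methylphenyl)methyl]-5,6,8a-trimethyl-2-oxodecahydronaphthalene-1-carboxylate
Conditions: SnCl4 (2 equiv), CH2Cl2, 0 → 25 °C
Reagents that add atoms: none
Why: SnCl4 chelates the β-keto ester as its tin enolate and the released proton adds to C8 of the ring-B alkene (Markovnikov), so that C8a becomes a tertiary carbocation that is captured by C1 of the enol; any O-alkylated dihydropyran should re-ionise and be funnelled to the C–C product. The closest known reaction type is the Lewis-acid-promoted cationic cyclisation of olefinic β-keto esters (the cationic counterpart of the Conia-ene reaction), known for monocyclic cyclohexenes that close to trans-decalins. Ring A closes in the 6-(enolendo)-exo-trig mode. C8a should be set by a chair–chair transition state in which the C4a side chain stays equatorial on ring B and C1 attacks from the α-face, leaving the C8a methyl group axial on the β-face (trans fusion), because β-attack would be syn-axial to the 5-methyl group; C1 is epimerisable and should settle with the ester equatorial. The step needs C- over O-alkylation, secured by the reversibility of O-alkylation, and enol capture over arene capture or hydride shift, secured by the far higher nucleophilicity of the tin enolate and by the equatorial arylmethyl group, which cannot reach C8a.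

Step 11
Reactants: 19 methyl (1S,4aR,5S,6S,8aR)-5-[(2,5-dimethoxy-3-methylphenyl)methyl]-5,6,8a-trimethyl-2-oxodecahydronaphthalene-1-carboxylate; 20 methyl prop-2-enoate
Product: 21 methyl (1S,4aR,5S,6S,8aR)-5-[(2,5-dimethoxy-3-methylphenyl)methyl]-1-(3-methoxy-3-oxopropyl)-5,6,8a-trimethyl-2-oxodecahydronaphthalene-1-carboxylate
Conditions: Cs2CO3 (0.2 equiv), MeCN, 40 °C
Reagents that add atoms: none
Why: Base-catalysed Michael addition of the cyclic β-keto ester installs the three-carbon chain regiospecifically at C1, the acceptor being expected to approach anti to the axial C8a methyl group, although this centre is reset in the next step.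

Step 12
Reactants: 21 methyl (1S,4aR,5S,6S,8aR)-5-[(2,5-dimethoxy-3-methylphenyl)methyl]-1-(3-methoxy-3-oxopropyl)-5,6,8a-trimethyl-2-oxodecahydronaphthalene-1-carboxylate
Product: 22 methyl 3-[(1S,4aR,5S,6S,8aR)-5-[(2,5-dimethoxy-3-methylphenyl)methyl]-5,6,8a-trimethyl-2-oxodecahydronaphthalen-1-yl]propanoate
Conditions: LiCl, H2O (2 equiv), DMSO, 150 °C
Reagents that add atoms: none
Why: Krapcho dealkoxycarbonylation should remove the activated ester at the quaternary carbon much faster than the unactivated chain ester, and the resulting ketone should equilibrate at C1 towards the epimer with the equatorial (β) side chain.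

Step 13
Reactants: 22 methyl 3-[(1S,4aR,5S,6S,8aR)-5-[(2,5-dimethoxy-3-methylphenyl)methyl]-5,6,8a-trimethyl-2-oxodecahydronaphthalen-1-yl]propanoate; 23 propan-2-one
Product: 24 methyl 3-[(1S,4aR,5S,6S,8aR)-5-[(2,5-dimethoxy-3-methylphenyl)methyl]-5,6,8a-trimethyl-2-(propan-2-ylidene)decahydronaphthalen-1-yl]propanoate
Conditions: TiCl4, Zn, pyridine, THF, reflux; slow addition of 22 and acetone (5 equiv)
Reagents that add atoms: none
Why: Crossed McMurry coupling with excess acetone on low-valent titanium should form the tetrasubstituted isopropylidene alkene directly from the C2 carbonyl under non-basic conditions, so that the C1 configuration set at the ketone stage is kept.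

Step 14
Reactants: 24 methyl 3-[(1S,4aR,5S,6S,8aR)-5-[(2,5-dimethoxy-3-methylphenyl)methyl]-5,6,8a-trimethyl-2-(propan-2-ylidene)decahydronaphthalen-1-yl]propanoate
Product: 25 3-[(1S,4aR,5S,6S,8aR)-5-[(2,5-dihydroxy-3-methylphenyl)methyl]-5,6,8a-trimethyl-2-(propan-2-ylidene)decahydronaphthalen-1-yl]propanoic acid
Conditions: NaSEt (10 equiv), DMF, 130 °C, argon; then 1 M HCl
Reagents that add atoms: none
Why: Nucleophilic demethylation with ethanethiolate (SN2 at methyl) should cleave both aryl methyl ethers and the methyl ester in one operation without acid that could isomerise the tetrasubstituted alkene.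

Compound list

1 | 2,6-dimethylbenzene-1,4-diol | Cc1cc(O)cc(C)c1O | starting material
2 | 2,5-dimethoxy-1,3-dimethylbenzene | Cc1cc(OC)cc(C)c1OC | intermediate
3 | 1-(bromomethyl)-2,5-dimethoxy-3-methylbenzene | BrCc1cc(OC)cc(C)c1OC | intermediate
4 | (E)-but-2-enal | C/C=C/C=O | starting material
5 | 2,3-dibromobutanal | CC(Br)C(Br)C=O | intermediate
6 | (Z)-2-bromobut-2-enal | C/C=C(\Br)C=O | intermediate
7 | [(2,5-dimethoxy-3-methylphenyl)methyl]zinc bromide | COc1cc(C)c(OC)c(C[Zn]Br)c1 | intermediate
8 | (E)-2-[(2,5-dimethoxy-3-methylphenyl)methyl]but-2-enal | C/C=C(/C=O)Cc1cc(OC)cc(C)c1OC | intermediate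
9 | methyl 4-oxobutanoate | COC(=O)CCC=O | starting material
10 | 2-(triphenyl-λ5-phosphanylidene)propanal | CC(C=O)=P(c1ccccc1)(c1ccccc1)c1ccccc1 | starting material
11 | methyl (E)-5-methyl-6-oxohex-4-enoate | COC(=O)CC/C=C(\C)C=O | intermediate
12 | methyl (E)-5-methylhepta-4,6-dienoate | COC(=O)CC/C=C(\C)C=C | intermediate
13 | methyl 3-[(1S,5S,6R)-6-[(2,5-dimethoxy-3-methylphenyl)methyl]-6-formyl-2,5-dimethylcyclohex-2-en-1-yl]propanoate (side chain cis to formyl, 5-methyl trans to formyl) | COC(=O)CC[C@H]1C(C)=CC[C@H](C)[C@]1(C=O)Cc2cc(OC)cc(C)c2OC | intermediate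
14 | 3-[(1S,5S,6R)-6-[(2,5-dimethoxy-3-methylphenyl)methyl]-6-(hydrazinylidenemethyl)-2,5-dimethylcyclohex-2-en-1-yl]propanoic acid | OC(=O)CC[C@H]1C(C)=CC[C@H](C)[C@]1(C=NN)Cc2cc(OC)cc(C)c2OC | intermediate
15 | 3-[(1S,5S,6S)-6-[(2,5-dimethoxy-3-methylphenyl)methyl]-2,5,6-trimethylcyclohex-2-en-1-yl]propanoic acid | OC(=O)CC[C@H]1C(C)=CC[C@H](C)[C@]1(C)Cc2cc(OC)cc(C)c2OC | intermediate
16 | potassium 3-methoxy-3-oxopropanoate | COC(=O)CC(=O)[O-].[K+] | starting material
17 | 3-[(1S,5S,6S)-6-[(2,5-dimethoxy-3-methylphenyl)methyl]-2,5,6-trimethylcyclohex-2-en-1-yl]-1-(1H-imidazol-1-yl)propan-1-one | O=C(CC[C@H]1C(C)=CC[C@H](C)[C@]1(C)Cc2cc(OC)cc(C)c2OC)n3ccnc3 | intermediate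
18 | methyl 5-[(1S,5S,6S)-6-[(2,5-dimethoxy-3-methylphenyl)methyl]-2,5,6-trimethylcyclohex-2-en-1-yl]-3-oxopentanoate | COC(=O)CC(=O)CC[C@H]1C(C)=CC[C@H](C)[C@]1(C)Cc2cc(OC)cc(C)c2OC | intermediate
19 | methyl (1S,4aR,5S,6S,8aR)-5-[(2,5-dimethoxy-3-methylphenyl)methyl]-5,6,8a-trimethyl-2-oxodecahydronaphthalene-1-carboxylate (trans-fused; C1 epimerisable, drawn with the ester equatorial) | O=C1CC[C@H]2[C@@](C)(CC[C@H](C)[C@]2(C)Cc3cc(OC)cc(C)c3OC)[C@@H]1C(=O)OC | intermediate
20 | methyl prop-2-enoate | COC(=O)C=C | starting material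
21 | methyl (1S,4aR,5S,6S,8aR)-5-[(2,5-dimethoxy-3-methylphenyl)methyl]-1-(3-methoxy-3-oxopropyl)-5,6,8a-trimethyl-2-oxodecahydronaphthalene-1-carboxylate (new chain α) | O=C1CC[C@H]2[C@@](C)(CC[C@H](C)[C@]2(C)Cc3cc(OC)cc(C)c3OC)[C@]1(CCC(=O)OC)C(=O)OC | intermediate
22 | methyl 3-[(1S,4aR,5S,6S,8aR)-5-[(2,5-dimethoxy-3-methylphenyl)methyl]-5,6,8a-trimethyl-2-oxodecahydronaphthalen-1-yl]propanoate | O=C1CC[C@H]2[C@@](C)(CC[C@H](C)[C@]2(C)Cc3cc(OC)cc(C)c3OC)[C@@H]1CCC(=O)OC | intermediate
23 | propan-2-one | CC(C)=O | starting material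
24 | methyl 3-[(1S,4aR,5S,6S,8aR)-5-[(2,5-dimethoxy-3-methylphenyl)methyl]-5,6,8a-trimethyl-2-(propan-2-ylidene)decahydronaphthalen-1-yl]propanoate | CC(C)=C1CC[C@H]2[C@@](C)(CC[C@H](C)[C@]2(C)Cc3cc(OC)cc(C)c3OC)[C@@H]1CCC(=O)OC | intermediate
25 | 3-[(1S,4aR,5S,6S,8aR)-5-[(2,5-dihydroxy-3-methylphenyl)methyl]-5,6,8a-trimethyl-2-(propan-2-ylidene)decahydronaphthalen-1-yl]propanoic acid | CC(C)=C1CC[C@H]2[C@@](C)(CC[C@H](C)[C@]2(C)Cc2cc(O)cc(C)c2O)[C@@H]1CCC(=O)O | target

Total step count: 14. Longest linear sequence: 11 steps (steps 1, 2, 4, 7, 8, 9, 10, 11, 12, 13, 14).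

Steps most likely to fail

Step 10. The C8a carbocation may be captured on the wrong face when ring B reacts through its other chair, which would give the cis-fused decalin. It may also be intercepted by the electron-rich arene, or lose its identity by elimination or a 1,2-hydride shift from C4a. The fallback sets out from 18 and avoids the free carbocation. Treatment with N-(phenylselanyl)phthalimide and SnCl4 in CH2Cl2 at −78 °C activates the alkene as a bridged seleniranium ion, which the tin enolate should open at C8a in an anti fashion (selenium-mediated carbocyclisation). This would give the 8β-phenylselanyl keto ester F1. Reductive removal of selenium with Bu3SnH and azobis(isobutyronitrile) in toluene at 80 °C comes back to the route at 19.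

Step 7. The hindered trisubstituted enal may add too slowly, with erosion of endo and enantiofacial selectivity or Lewis-acid-induced oligomerisation of the diene. The fallback sets out from 12 and 8 and gives up catalytic asymmetric induction. The cycloaddition is run with stoichiometric Me2AlCl in CH2Cl2 at −40 °C to give the racemic formyl ester F2. Saponification and Wolff–Kishner reduction under the conditions of step 8 give the racemic acid F3. Resolution by crystallisation with 1-phenylethanamine, using the enantiomer that precipitates the (1S,5S,6S)-acid, gives the diastereomerically pure ammonium salt F4, and acidification with 1 M HCl comes back to the route at 15.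

Step 13. Homocoupling of acetone may outrun cross-coupling at the hindered ketone, the ketone may couple reductively with the side-chain ester, or C1 may epimerise on the Lewis-acidic titanium surface. The fallback sets out from 22 and splits the olefination into two operations. Ramirez dibromo-olefination (CBr4, PPh3, toluene, 80 °C) gives the 1,1-dibromoalkene F5. Twofold Negishi methylation (MeZnCl, Pd(PtBu3)2, THF, 50 °C) comes back to the route at 24.

Further compounds
F1 | step 10 | methyl 5-[(2,5-dimethoxy-3-methylphenyl)methyl]-5,6,8a-trimethyl-2-oxo-8-(phenylselanyl)decahydronaphthalene-1-carboxylate (configuration of 19, selenium β at C8) | O=C1CC[C@H]2[C@@](C)([C@@H]([Se]c3ccccc3)C[C@H](C)[C@]2(C)Cc4cc(OC)cc(C)c4OC)[C@@H]1C(=O)OC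
F2 | step 7 | racemic methyl 3-[6-[(2,5-dimethoxy-3-methylphenyl)methyl]-6-formyl-2,5-dimethylcyclohex-2-en-1-yl]propanoate (relative configuration of 13; one enantiomer drawn) | COC(=O)CC[C@H]1C(C)=CC[C@H](C)[C@]1(C=O)Cc2cc(OC)cc(C)c2OC
F3 | step 7 | racemic 3-[6-[(2,5-dimethoxy-3-methylphenyl)methyl]-2,5,6-trimethylcyclohex-2-en-1-yl]propanoic acid (relative configuration of 15; one enantiomer drawn) | OC(=O)CC[C@H]1C(C)=CC[C@H](C)[C@]1(C)Cc2cc(OC)cc(C)c2OC
F4 | step 7 | 1-phenylethanaminium 3-[(1S,5S,6S)-6-[(2,5-dimethoxy-3-methylphenyl)methyl]-2,5,6-trimethylcyclohex-2-en-1-yl]propanoate (one enantiomer of the amine; its stereocentre left unspecified in the SMILES) | CC([NH3+])c3ccccc3.[O-]C(=O)CC[C@H]1C(C)=CC[C@H](C)[C@]1(C)Cc2cc(OC)cc(C)c2OC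
F5 | step 13 | methyl 3-[(1S,4aR,5S,6S,8aR)-2-(dibromomethylidene)-5-[(2,5-dimethoxy-3-methylphenyl)methyl]-5,6,8a-trimethyldecahydronaphthalen-1-yl]propanoate | BrC(Br)=C1CC[C@H]2[C@@](C)(CC[C@H](C)[C@]2(C)Cc3cc(OC)cc(C)c3OC)[C@@H]1CCC(=O)OC
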